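Ring A is disconnected at C2–C3 and C4–C5, leading back to a 4-methyl-3-oxidopyrylium-type ylide and 2,3-dihydrofuran. The feature exploited is transannular. O–C2 and the sole CH2 of ring A (C5) face each other across the seven-membered ring, both on the side away from lactone ring B. A single ether bridge C2–O–C5 beside a C6 ketone can therefore stand in for both. One enantioselective (5+2) cycloaddition closes ring A, brings in the future ring B and sets C2, C3 and C4. Its precursor is a racemic 6-aroyloxy-4-methylpyranone made by Achmatowicz rearrangement. The rigid bridge then steers reagents at C7 and C1 before SmI2 cuts the C5–O bond.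

Key step: step 4

Numbering:
- Ring A (cycloheptane): C1 is the tertiary carbinol bearing the crotonoyl group, C2 the CH–O-angelate, C3 the lactone CH–O, C4 the ring-fusion CH, C5 the CH2, C6 the CHOH, C7 the CH–CH3.
- Ring B (lactone): C11 is the alpha carbon, C12 the carbonyl, C13 the exocyclic methylene.
- "Bridge face" is the face of ring A carrying the C2 oxygen. "Lactone face" is the opposite one.
- In the target, C2–O, C6–OH and the crotonoyl group lie on the bridge face. C3–O, C4–C11, C7–CH3 and C1–OH lie on the lactone face.

Assumption: the (R,R) antipode of the aminothiourea is written. The sense of induction cannot be derived for this new pyranone, so a first run settles which antipode gives 8 rather than its mirror image. Both antipodes are available.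

Design remarks:
- The ether-to-lactone oxidation is placed before any C=C or C≡C is introduced.
- The crotonoyl ketone travels as an alkyne and the C11=C13 methylene as its Mannich base. An alpha-ketol, an enone or an acrylate would not survive SmI2 or the directed hydride.
- The C11 centre (20–28), the side-chain carbinol centre (16–30) and the allene axis (31) are all erased later.

Step 1
Reactants: 1 3-methylfuran-2-carboxylic acid
Product: 2 (3-methylfuran-2-yl)methanol
Conditions: LiAlH4, THF, 0 °C to reflux; Fieser work-up
Reagents that add atoms: none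
Why: Standard LiAlH4 reduction of a carboxylic acid to the primary alcohol, to which the furan ring is inert; no stereocentre is created.

Step 2
Reactants: 2 (3-methylfuran-2-yl)methanol
Product: 3 6-hydroxy-4-methyl-2H-pyran-3(6H)-one (racemic lactol)
Conditions: mCPBA, CH2Cl2, 0 °C to rt
Reagents that add atoms: mCPBA OOC(=O)c1cccc(Cl)c1
Why: Achmatowicz rearrangement: peracid oxidation of the furfuryl alcohol and recyclisation through the side-chain hydroxyl give the pyranone lactol, in which the former CH2OH carbon and furan C2, C3 (with its methyl), C4 and C5 become the future C5, C6, C7, C1 and C2; the lactol centre is racemic and is lost later.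

Step 3
Reactants: 3 6-hydroxy-4-methyl-2H-pyran-3(6H)-one
Product: 4 6-(3,4,5-trifluorobenzoyloxy)-4-methyl-2H-pyran-3(6H)-one (racemic)
Conditions: 3,4,5-trifluorobenzoyl chloride, pyridine, CH2Cl2, −20 to 0 °C
Reagents that add atoms: 3,4,5-trifluorobenzoyl chloride O=C(Cl)c1cc(F)c(F)c(F)c1
Why: O-Acylation of the lactol; the electron-poor benzoate replaces the usual acetate because it ionises more easily once bound by thioureas and forms a tighter chiral ion pair, while pyridine at low temperature is too weak a base to release the ylide prematurely.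

Step 4
Reactants: 4 6-(3,4,5-trifluorobenzoyloxy)-4-methyl-2H-pyran-3(6H)-one; 5 2,3-dihydrofuran
Product: 8 endo cycloadduct (oxygen bridge C2–O–C5; C6 ketone; C7-methyl enone; tetrahydrofuran cis-fused at C3/C4 anti to the bridge), via aminopyrylium carboxylate 6 (not isolated), via adduct imine 7 (not isolated)
Conditions: 5 (10 equiv), 1-[(1R,2R)-2-aminocyclohexyl]-3-[3,5-bis(trifluoromethyl)phenyl]thiourea (20 mol %), N,N'-bis[3,5-bis(trifluoromethyl)phenyl]thiourea (20 mol %), AcOH (20 mol %), toluene, rt to 40 °C
Reagents that add atoms: none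
Why: The primary amine of the catalyst condenses with the ketone of 4 (future C6) and the two thioureas pull off the carboxylate, giving aminopyrylium 6, the nitrogen analogue of the 4-methyl-3-oxidopyrylium ylide, which adds suprafacially in one concerted [π4s+π2s] event across the C=C of 5, after which hydrolysis of imine 7 frees 8 and the amine. The closest known reaction type is the intermolecular enantioselective (5+2) cycloaddition of pyrylium intermediates with acyclic vinyl ethers under aminothiourea/thiourea co-catalysis, applied here to a cyclic enol ether. Ring A closes by cycloaddition (C2–C3 and C4–C5 are made together, with no separate ring-closing event), the pyran oxygen ends as the C2–O–C5 bridge and the dihydrofuran ring arrives as the cis-fused precursor of ring B. C3/C4 are cis because the Z-alkene adds suprafacially, C2/C5 are tied by the bridge, the relation between the two pairs follows from endo approach (ring oxygen and CH2 of 5 tucked under the cationic π-system, hence anti to the bridge), and the absolute sense comes from the chiral amine–carboxylate ion pair that covers one face of 6. Regiochemistry requires the nucleophilic β-carbon of 5 (future C4) to bond to the pyrylium terminus next to the C–N carbon (future C5), where both frontier orbitals are largest, which puts the alkoxy carbon on C2 as with other enol ethers. The C7 methyl sits on a carbon that forms no bond and points away from the dipolarophile, and the large excess of 5 outruns pyrylium dimerisation.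

Step 5
Reactants: 8 endo cycloadduct
Product: 9 C6 allylic alcohol (hydroxyl on the lactone face, endo)
Conditions: NaBH4, CeCl3·7H2O, MeOH, −78 to 0 °C
Reagents that add atoms: none
Why: Luche 1,2-reduction of the enone; hydride arrives from the bridge face because the endo-fused tetrahydrofuran closes the other face, so the hydroxyl lies on the lactone face, a provisional centre that only masks the ketone and is erased in step 13.

Step 6
Reactants: 9 C6 allylic alcohol
Product: 10 C6 tert-butyldimethylsilyl ether
Conditions: TBSOTf, 2,6-lutidine, CH2Cl2, 0 °C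
Reagents that add atoms: TBSOTf CC(C)(C)[Si](C)(C)OS(=O)(=O)C(F)(F)F
Why: Silyl ether formation with the reactive triflate suits the hindered endo alcohol, and the TBS group withstands borane, RuO4, organocerium reagents and amide bases.

Step 7
Reactants: 10 C6 tert-butyldimethylsilyl ether
Product: 12 C1 alcohol (C1 hydroxyl and C7 hydrogen on the bridge face; C7 methyl on the lactone face), via C1 alkylborane 11 (not isolated)
Conditions: BH3·THF, THF, 0 °C to rt; then NaOH, H2O2, 0 °C
Reagents that add atoms: hydrogen peroxide OO
Why: Brown hydroboration–oxidation: borane adds syn from the open bridge face with boron on the less substituted C1, so hydrogen enters C7 on the bridge face and pushes the methyl group to the lactone face as in the target, and oxidation with retention gives the C1 alcohol.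

Step 8
Reactants: 12 C1 alcohol
Product: 14 C1 keto lactone (ring B now a γ-lactone; bridge and C6 silyl ether intact), via C1 keto ether 13 (not isolated)
Conditions: RuCl3·xH2O (5 mol %), NaIO4, EtOAc–MeCN–H2O, rt
Reagents that add atoms: sodium periodate [Na+].[O-]I(=O)(=O)=O
Why: RuO4 oxidation (catalytic RuCl3, periodate as terminal oxidant) first turns the C1 alcohol into the ketone and then the only unhindered and electronically undeactivated O–CH2 group (C12) into the lactone carbonyl, a known ether-to-lactone oxidation placed here because no alkene or alkyne is yet present; the near-neutral medium should leave C7 untouched.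

Step 9
Reactants: 15 (S)-but-3-yn-2-ol
Product: 16 (S)-but-3-yn-2-yl pivalate
Conditions: pivaloyl chloride, pyridine, DMAP (cat.), CH2Cl2, 0 °C to rt
Reagents that add atoms: pivaloyl chloride CC(C)(C)C(=O)Cl
Why: Simple esterification; the pivalate has no alpha hydrogens and a shielded carbonyl, so it survives the amide bases of steps 10 and 11, and the single enantiomer keeps all later intermediates single diastereomers although this centre is finally erased.

Step 10
Reactants: 14 C1 keto lactone; 16 (S)-but-3-yn-2-yl pivalate
Product: 19 C1 tertiary propargylic alcohol (alkynyl chain on the bridge face; C1 hydroxyl on the lactone face), via lithium acetylide 17 (not isolated), via dichlorocerium acetylide 18 (not isolated)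
Conditions: 16, LDA, THF, −78 °C; CeCl3 (anhydrous), −78 °C; then 14, −78 °C
Reagents that add atoms: none
Why: Organocerium 1,2-addition of an acetylide, a slim and weakly basic nucleophile that prefers the ketone to the lactone and does not enolise towards C7; it attacks C1 from the bridge face because the lactone face is closed by ring B and the C7 methyl, which places the carbon chain on the bridge face and the tertiary hydroxyl on the lactone face as in the target.

Step 11
Reactants: 19 C1 tertiary propargylic alcohol
Product: 20 C11 (dimethylamino)methyl lactone (Mannich base; aminomethyl group on the convex face of ring B, cis to H4)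
Conditions: LDA (2.3 equiv), THF, −78 °C; Eschenmoser's salt, −78 to 0 °C
Reagents that add atoms: Eschenmoser's salt C[N+](C)=C.[I-]
Why: Mannich reaction of the lactone enolate (the only enolisable carbonyl, the first equivalent of LDA being taken by the C1 hydroxyl) with Eschenmoser's salt, the iminium ion entering from the convex face of ring B; the amine is kept as a masked form of the C11=C13 methylene group, which would not survive SmI2.

Step 12
Reactants: 20 C11 Mannich base
Product: 21 C6 alcohol
Conditions: HF·pyridine, THF, 0 °C to rt
Reagents that add atoms: none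
Why: Fluoride-mediated cleavage of the silyl ether under mildly acidic conditions that spare the pivalate, the lactone and the tertiary propargylic alcohol.

Step 13
Reactants: 21 C6 alcohol
Product: 22 C6 ketone (bridge still intact)
Conditions: Dess–Martin periodinane, CH2Cl2, 0 °C to rt
Reagents that add atoms: none
Why: Dess–Martin oxidation of the only secondary alcohol restores the C6 ketone under non-basic conditions, so neither C7 epimerisation nor retro-aldol cleavage of the beta-hydroxy ketone is expected, and the acetic acid released keeps the amine protonated.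

Step 14
Reactants: 22 C6 ketone
Product: 23 ring-opened hydroxy ketone (free C2 hydroxyl on the bridge face; C5 now CH2)
Conditions: SmI2 (2.5 equiv), THF–MeOH, −78 °C
Reagents that add atoms: none
Why: SmI2 reduction of an alpha-alkoxy ketone: two single-electron transfers expel the strained C5–O bond, which is aligned with the carbonyl π-system, giving the C2 alkoxide and a samarium enolate that methanol protonates at C5; alkyne, propargylic pivalate, lactone and amine are not reduced by divalent samarium at this temperature, and C7 is not part of the enolate.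

Step 15
Reactants: 23 ring-opened hydroxy ketone; 24 angelic acid
Product: 26 C2 angelate, via angelic trichlorobenzoic anhydride 25 (not isolated)
Conditions: 24, 2,4,6-trichlorobenzoyl chloride, Et3N, toluene, rt; then 23, toluene, 80 °C (no DMAP)
Reagents that add atoms: none
Why: Yamaguchi-type mixed-anhydride esterification run without DMAP, the known way to make angelates without Z-to-E isomerisation; only the secondary C2 hydroxyl can react because the C1 hydroxyl is tertiary.

Step 16
Reactants: 26 C2 angelate
Product: 27 C1,C6-diol (C6 hydroxyl on the bridge face)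
Conditions: Me4NBH(OAc)3, MeCN–AcOH, −30 to −20 °C
Reagents that add atoms: none
Why: Evans–Saksena reduction: the C1 hydroxyl on the lactone face exchanges onto boron and delivers hydride to the same face of the C6 ketone through a six-membered transition state, so the new hydroxyl appears on the bridge face (1,3-anti diol) as in the target, while esters, lactone and alkyne are inert to the triacetoxyborohydride.

Step 17
Reactants: 27 C1,C6-diol
Product: 29 α-methylene lactone diol, via trimethylammonium iodide 28 (not isolated)
Conditions: MeI, CH2Cl2, rt; then sat. aq. NaHCO3, rt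
Reagents that add atoms: none
Why: Exhaustive methylation and E1cB (Hofmann-type) elimination of the beta-ammonio lactone, the standard second half of the Eschenmoser methylenation, under bicarbonate conditions too mild to touch the esters.

Step 18
Reactants: 29 α-methylene lactone diol
Product: 30 C1,C6-bis(trimethylsilyl) ether
Conditions: TMSOTf, 2,6-lutidine, CH2Cl2, −78 to 0 °C
Reagents that add atoms: TMSOTf C[Si](C)(C)OS(=O)(=O)C(F)(F)F
Why: Silylation of both hydroxyls; the C1 hydroxyl must be capped because a free alpha-hydroxyl would add to the gold-activated allene of step 19 and close a dihydrofuran.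

Step 19
Reactants: 30 C1,C6-bis(trimethylsilyl) ether
Product: 33 CNP0149130.1 (target), via allenyl pivalate 31 (not isolated), via silylated enone 32 (not isolated)
Conditions: (Ph3P)AuNTf2 (5 mol %), wet butanone, rt; then HF·pyridine, 0 °C
Reagents that add atoms: none
Why: Gold-catalysed [3,3] acyloxy shift of the propargylic pivalate to the allenyl ester followed by hydrolysis in the wet solvent, a known Meyer–Schuster-type route from propargylic esters to E-enones that puts the carbonyl on the carbon attached to C1; fluoride then removes both silyl groups without touching the enone, the methylene lactone or the angelate.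

Compound list
1 | 3-methylfuran-2-carboxylic acid | Cc1ccoc1C(=O)O | starting material
2 | (3-methylfuran-2-yl)methanol | Cc1ccoc1CO | intermediate
3 | 6-hydroxy-4-methyl-2H-pyran-3(6H)-one, racemic | CC1=CC(O)OCC1=O | intermediate
4 | 6-(3,4,5-trifluorobenzoyloxy)-4-methyl-2H-pyran-3(6H)-one, racemic | CC1=CC(OC(=O)c2cc(F)c(F)c(F)c2)OCC1=O | intermediate
5 | 2,3-dihydrofuran | C1CC=CO1 | starting material
6 | catalyst-bound 3-amino-4-methylpyrylium 3,4,5-trifluorobenzoate (not isolated) | Cc1cc[o+]cc1N[C@@H]2CCCC[C@H]2NC(=S)Nc3cc(cc(c3)C(F)(F)F)C(F)(F)F.[O-]C(=O)c4cc(F)c(F)c(F)c4 | intermediate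
7 | catalyst-bound C6 imine of the endo cycloadduct (not isolated) | C1CO[C@@H]2[C@H]1[C@@H]3C(=N[C@@H]4CCCC[C@H]4NC(=S)Nc5cc(cc(c5)C(F)(F)F)C(F)(F)F)C(C)=C[C@H]2O3 | intermediate
8 | endo cycloadduct: C2–O–C5 bridge, C6 ketone, C7-methyl enone, cis-fused tetrahydrofuran at C3/C4 anti to the bridge | C1CO[C@@H]2[C@H]1[C@@H]3C(=O)C(C)=C[C@H]2O3 | intermediate
9 | C6 allylic alcohol, hydroxyl endo (lactone face) | C1CO[C@@H]2[C@H]1[C@@H]3[C@H](O)C(C)=C[C@H]2O3 | intermediate
10 | C6 TBS ether of 9 | C1CO[C@@H]2[C@H]1[C@@H]3[C@H](O[Si](C)(C)C(C)(C)C)C(C)=C[C@H]2O3 | intermediate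
11 | C1 alkylborane, boron and C7–H on the bridge face (not isolated) | C1CO[C@@H]2[C@H]1[C@@H]3[C@H](O[Si](C)(C)C(C)(C)C)[C@H](C)[C@@H](B)[C@H]2O3 | intermediate
12 | C1 alcohol, hydroxyl exo, C7 methyl endo | C1CO[C@@H]2[C@H]1[C@@H]3[C@H](O[Si](C)(C)C(C)(C)C)[C@H](C)[C@@H](O)[C@H]2O3 | intermediate
13 | C1 ketone with intact tetrahydrofuran (not isolated) | C1CO[C@@H]2[C@H]1[C@@H]3[C@H](O[Si](C)(C)C(C)(C)C)[C@H](C)C(=O)[C@H]2O3 | intermediate
14 | C1 keto lactone | C1C(=O)O[C@@H]2[C@H]1[C@@H]3[C@H](O[Si](C)(C)C(C)(C)C)[C@H](C)C(=O)[C@H]2O3 | intermediate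
15 | (S)-but-3-yn-2-ol | C#C[C@H](C)O | starting material
16 | (S)-but-3-yn-2-yl pivalate | C#C[C@H](C)OC(=O)C(C)(C)C | intermediate
17 | lithium acetylide of 16 (not isolated) | [Li]C#C[C@H](C)OC(=O)C(C)(C)C | intermediate
18 | dichlorocerium acetylide of 16 (not isolated) | Cl[Ce](Cl)C#C[C@H](C)OC(=O)C(C)(C)C | intermediate
19 | C1 tertiary propargylic alcohol, alkynyl on the bridge face | C1C(=O)O[C@@H]2[C@H]1[C@@H]3[C@H](O[Si](C)(C)C(C)(C)C)[C@H](C)[C@@](O)(C#C[C@H](C)OC(=O)C(C)(C)C)[C@H]2O3 | intermediate
20 | C11 (dimethylamino)methyl lactone | CN(C)C[C@@H]1C(=O)O[C@@H]2[C@H]1[C@@H]3[C@H](O[Si](C)(C)C(C)(C)C)[C@H](C)[C@@](O)(C#C[C@H](C)OC(=O)C(C)(C)C)[C@H]2O3 | intermediate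
21 | C6 alcohol (silyl group removed) | CN(C)C[C@@H]1C(=O)O[C@@H]2[C@H]1[C@@H]3[C@H](O)[C@H](C)[C@@](O)(C#C[C@H](C)OC(=O)C(C)(C)C)[C@H]2O3 | intermediate
22 | bridged C6 ketone | CN(C)C[C@@H]1C(=O)O[C@@H]2[C@H]1[C@@H]3C(=O)[C@H](C)[C@@](O)(C#C[C@H](C)OC(=O)C(C)(C)C)[C@H]2O3 | intermediate
23 | ring-opened C6 ketone with free C2 hydroxyl and C5H2 | CN(C)C[C@@H]1C(=O)O[C@@H]2[C@H]1CC(=O)[C@H](C)[C@@](O)(C#C[C@H](C)OC(=O)C(C)(C)C)[C@H]2O | intermediate
24 | angelic acid, (Z)-2-methylbut-2-enoic acid | C/C=C(/C)C(=O)O | starting material
25 | angelic 2,4,6-trichlorobenzoic anhydride (not isolated) | C/C=C(/C)C(=O)OC(=O)c1c(Cl)cc(Cl)cc1Cl | intermediate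
26 | C2 angelate, C6 ketone | CN(C)C[C@@H]1C(=O)O[C@@H]2[C@H]1CC(=O)[C@H](C)[C@@](O)(C#C[C@H](C)OC(=O)C(C)(C)C)[C@H]2OC(=O)/C(C)=C\C | intermediate
27 | C1,C6-diol, C6 hydroxyl on the bridge face | CN(C)C[C@@H]1C(=O)O[C@@H]2[C@H]1C[C@@H](O)[C@H](C)[C@@](O)(C#C[C@H](C)OC(=O)C(C)(C)C)[C@H]2OC(=O)/C(C)=C\C | intermediate
28 | trimethylammonium iodide of 27 (not isolated) | C[N+](C)(C)C[C@@H]1C(=O)O[C@@H]2[C@H]1C[C@@H](O)[C@H](C)[C@@](O)(C#C[C@H](C)OC(=O)C(C)(C)C)[C@H]2OC(=O)/C(C)=C\C.[I-] | intermediate
29 | α-methylene lactone diol | C=C1C(=O)O[C@@H]2[C@H]1C[C@@H](O)[C@H](C)[C@@](O)(C#C[C@H](C)OC(=O)C(C)(C)C)[C@H]2OC(=O)/C(C)=C\C | intermediate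
30 | C1,C6-bis(trimethylsilyl) ether of 29 | C=C1C(=O)O[C@@H]2[C@H]1C[C@@H](O[Si](C)(C)C)[C@H](C)[C@@](O[Si](C)(C)C)(C#C[C@H](C)OC(=O)C(C)(C)C)[C@H]2OC(=O)/C(C)=C\C | intermediate
31 | allenyl pivalate, axis not specified (not isolated) | C=C1C(=O)O[C@@H]2[C@H]1C[C@@H](O[Si](C)(C)C)[C@H](C)[C@@](O[Si](C)(C)C)(C(OC(=O)C(C)(C)C)=C=CC)[C@H]2OC(=O)/C(C)=C\C | intermediate
32 | bis-silylated (E)-crotonoyl compound (not isolated) | C=C1C(=O)O[C@@H]2[C@H]1C[C@@H](O[Si](C)(C)C)[C@H](C)[C@@](O[Si](C)(C)C)(C(=O)/C=C/C)[C@H]2OC(=O)/C(C)=C\C | intermediate
33 | CNP0149130.1 | C=C1C(=O)O[C@@H]2[C@H]1C[C@@H](O)[C@H](C)[C@@](O)(C(=O)/C=C/C)[C@H]2OC(=O)/C(C)=C\C | target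

Total step count: 19. Longest linear sequence: 18 (steps 1–8 and 10–19).

Steps most likely to fail

Step 4. Three things may go wrong:
- Addition to a 1,2-disubstituted cyclic enol ether may be slow enough for the pyrylium to dimerise.
- Imine formation next to the C7 methyl may be sluggish.
- Endo or facial selectivity may be eroded, and the acids present also consume some 5.

Fallback (from 4 and 5, back at 9): enantiocontrol is moved from the catalyst to a resolution while the same bonds are formed. 4 is treated with iPr2NEt in CH2Cl2 and excess 5 at 40 °C, which releases free 4-methyl-3-oxidopyrylium F1. Its base-mediated cycloaddition should give the racemic endo adduct, that is 8 together with ent-8 F2. Luche reduction as in step 5 gives 9 together with ent-9 F3. Esterification with (S)-O-methylmandelic acid (DCC, DMAP, CH2Cl2) gives two diastereomers, the mandelate of 9 F4 and the mandelate of ent-9 F5. These are separated by chromatography or crystallisation. K2CO3 in MeOH cleaves F4 to 9.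

Step 15. Acylation of the hindered C2 hydroxyl may be slow. Prolonged heating may then cause Z-to-E isomerisation of the acyl group, epimerisation at C7 next to the C6 ketone, dehydration or retro-aldol opening of the beta-hydroxy ketone, or transannular hemiketalisation that hides the hydroxyl.

Fallback (from 23, back at 27): acylation and reduction change places, so that no ketone is present when heat is applied. 23 is first reduced with Me4NBH(OAc)3 as in step 16 to the C1,C2,C6-triol F6. The least hindered hydroxyl, at C6, is silylated selectively (TESCl, imidazole, CH2Cl2, −20 °C) to the C6 triethylsilyl ether F7. Anhydride 25 in hot toluene then acylates the remaining secondary hydroxyl to give the silylated C2 angelate F8. HF·pyridine removes the silyl group and gives 27.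

Step 19. Three things may go wrong:
- Early loss of the C1 silyl group may allow cyclisation onto the activated allene.
- A competing 1,2-acyloxy shift may occur at the crowded alkyne.
- Hydrolysis of the hindered allenyl ester may be slow.

Fallback (from 29, back at 33): the free C1 hydroxyl delivers the oxygen instead of being protected. 29 is carboxylated and cyclised with CO2 (AgOAc cat., DBU, MeCN). This is the known 5-exo-dig route from tertiary propargylic alcohols to alkylidene carbonates. It gives the spiro (Z)-alkylidene cyclic carbonate F9, with oxygen on the alkyne carbon next to C1. Water opens the carbonate with loss of CO2 to the beta-pivaloyloxy ketone F10. DBU then eliminates pivalic acid (E1cB) to give 33.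

Further compounds
F1 | step 4 | 4-methyl-3-oxidopyrylium | Cc1cc[o+]cc1[O-]
F2 | step 4 | ent-8 | C1CO[C@H]2[C@@H]1[C@H]3C(=O)C(C)=C[C@@H]2O3
F3 | step 4 | ent-9 | C1CO[C@H]2[C@@H]1[C@H]3[C@@H](O)C(C)=C[C@@H]2O3
F4 | step 4 | (S)-O-methylmandelate of 9 | C1CO[C@@H]2[C@H]1[C@@H]3[C@H](OC(=O)[C@@H](OC)c4ccccc4)C(C)=C[C@H]2O3
F5 | step 4 | (S)-O-methylmandelate of ent-9 | C1CO[C@H]2[C@@H]1[C@H]3[C@@H](OC(=O)[C@@H](OC)c4ccccc4)C(C)=C[C@@H]2O3
F6 | step 15 | C1,C2,C6-triol | CN(C)C[C@@H]1C(=O)O[C@@H]2[C@H]1C[C@@H](O)[C@H](C)[C@@](O)(C#C[C@H](C)OC(=O)C(C)(C)C)[C@H]2O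
F7 | step 15 | C6 triethylsilyl ether of F6 | CN(C)C[C@@H]1C(=O)O[C@@H]2[C@H]1C[C@@H](O[Si](CC)(CC)CC)[C@H](C)[C@@](O)(C#C[C@H](C)OC(=O)C(C)(C)C)[C@H]2O
F8 | step 15 | C2 angelate of F7 | CN(C)C[C@@H]1C(=O)O[C@@H]2[C@H]1C[C@@H](O[Si](CC)(CC)CC)[C@H](C)[C@@](O)(C#C[C@H](C)OC(=O)C(C)(C)C)[C@H]2OC(=O)/C(C)=C\C
F9 | step 19 | spiro (Z)-alkylidene cyclic carbonate at C1 | C=C1C(=O)O[C@@H]2[C@H]1C[C@@H](O)[C@H](C)[C@@](O3)(/C(OC3=O)=C/[C@H](C)OC(=O)C(C)(C)C)[C@H]2OC(=O)/C(C)=C\C
F10 | step 19 | beta-pivaloyloxy ketone | C=C1C(=O)O[C@@H]2[C@H]1C[C@@H](O)[C@H](C)[C@@](O)(C(=O)C[C@H](C)OC(=O)C(C)(C)C)[C@H]2OC(=O)/C(C)=C\C
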